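**Plan**

1. Locants: hydroazulene C1–C10 (C1/C5 ring fusion, C4=C17H2, C10=C18H2), side chain C11(C19H3)–C12–C13–C14=C15 on C7. Retrosynthetic cuts: C11–C12 (radical conjugate addition); one carbonyl carbon excised from C19 as CO2 (it had tied C19 to O6 as a lactone); C9–C10 (Nozaki–Hiyama–Kishi); C11=C19 and C6–C7 (Z-selective HWE/lactonisation, syn-aldol); C5–C6, C4=C17 and C1–C10 (two conjugate additions on a cyclopentenone).
2. Forward order: five-membered ring first (C1, then C5/C4=C17, then C3), then the δ-lactone on C6/C7, then the seven-membered ring by closing C9–C10, then union with the side-chain acid, then lactone opening and decarboxylation to C19H3, diol unmasking, acetylation, desilylation.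
3. Enabling feature: O6 and the C11 methyl carbon C19 are 1,3-related across C7, so one carbonyl can bridge them into a temporary α,β-unsaturated δ-lactone ring (O6–C(=O)–C19=C11–C7–C6) cis-fused to the C6–C7 bond of the cycloheptane. This makes C11 the β-carbon of an acceptor held inside a ring.
4. The C12/C13 syn-diacetate is a trans-1,3-dioxolane, i.e. L-tartaric acid with one carboxyl as a traceless radical precursor at C12 and the other turned into the isobutenyl end.
5. Stereochemistry: C1 from (R)-4-silyloxycyclopentenone (anti conjugate addition), C5 trans to C1, C3 by CBS reduction, C6/C7 by auxiliary-controlled syn-aldol, C9 in the NHK closure (substrate control), C11 by attack anti to C7–C8 on the cis-fused lactone, C12 trans to C13 on the dioxolane (stereoconvergent), C13 from L-tartrate.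

Key step: step 19

Assumption: compounds 1, 12, 13 and 23 are taken as commercial; TBDPS is used on O3 and O9 so that the acetonide can later be removed with acid.

**Step 1**
Reactants: 1 (R)-4-[(tert-butyldimethylsilyl)oxy]cyclopent-2-en-1-one
Product: 3 (R)-4-[1-(trimethylsilyl)ethenyl]cyclopent-2-en-1-one, via β-silyloxy ketone 2 (not isolated)
Conditions: [1-(trimethylsilyl)ethenyl]MgBr, CuBr·SMe2 (10 mol%), THF, −78 °C; then DBU, CH2Cl2, −20 °C
Reagents that add atoms: [1-(trimethylsilyl)ethenyl]magnesium bromide, C=C([Mg]Br)[Si](C)(C)C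
Why: Copper-catalysed conjugate addition should occur anti to the silyloxy group and so set C1, and E1cB loss of silanol from the β-silyloxy ketone should then give the 4-substituted enone.

**Step 2**
Reactants: 3 (R)-4-[1-(trimethylsilyl)ethenyl]cyclopent-2-en-1-one
Product: 6 (3S,4R)-3-{[dimethyl(propan-2-yloxy)silyl]methyl}-2-methylidene-4-[1-(trimethylsilyl)ethenyl]cyclopentan-1-one, via Mannich base 4 (not isolated), via methiodide salt 5 (not isolated)
Conditions: (i-PrO)Me2SiCH2MgCl, CuBr·SMe2 (10 mol%), THF, −78 °C; CH2=NMe2+ I−, −78 to 0 °C; MeI, CH2Cl2; aq. NaHCO3, rt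
Reagents that add atoms: {[dimethyl(propan-2-yloxy)silyl]methyl}magnesium chloride, CC(C)O[Si](C)(C)C[Mg]Cl; N,N-dimethylmethyleneiminium iodide, C=[N+](C)C.[I-]
Why: A second copper-catalysed conjugate addition (Tamao hydroxymethyl-anion equivalent) should go trans to the C1 substituent and set C5, and the enolate is methylenated by Eschenmoser aminomethylation, quaternisation and elimination.

**Step 3**
Reactants: 6 (3S,4R)-3-{[dimethyl(propan-2-yloxy)silyl]methyl}-2-methylidene-4-[1-(trimethylsilyl)ethenyl]cyclopentan-1-one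
Product: 7 (1S,3S,4R)-3-{[dimethyl(propan-2-yloxy)silyl]methyl}-2-methylidene-4-[1-(trimethylsilyl)ethenyl]cyclopentan-1-ol
Conditions: (R)-Me-CBS (0.2 equiv), catecholborane, toluene, −78 °C
Reagents that add atoms: none
Why: Corey–Bakshi–Shibata 1,2-reduction, with the alkenyl carbon C4 as the large group, should set C3 under reagent control.

**Step 4**
Reactants: 7 (1S,3S,4R)-3-{[dimethyl(propan-2-yloxy)silyl]methyl}-2-methylidene-4-[1-(trimethylsilyl)ethenyl]cyclopentan-1-ol
Product: 8 tert-butyldiphenylsilyl ether of 7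
Conditions: TBDPSCl, imidazole, DMF, rt
Reagents that add atoms: tert-butyl(chloro)diphenylsilane, CC(C)(C)[Si](Cl)(c1ccccc1)c1ccccc1
Why: Standard silylation of the allylic alcohol gives an acid-stable ether that lasts to the final step.

**Step 5**
Reactants: 8 tert-butyldiphenylsilyl ether of 7
Product: 9 the 4-(1-iodoethenyl) analogue of 8 (iodine in place of SiMe3)
Conditions: NIS, MeCN/ClCH2CN (4:1), 0 °C
Reagents that add atoms: N-iodosuccinimide, O=C1CCC(=O)N1I
Why: Ipso-iododesilylation of the vinylsilane (β-silyl cation pathway) should give the 2-iodo-1-alkene needed for the later chromium-mediated closure.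

**Step 6**
Reactants: 9 the 4-(1-iodoethenyl) analogue of 8
Product: 10 the 3-(hydroxymethyl) compound (CH2OH in place of the silylmethyl group of 9)
Conditions: KF, KHCO3, 30% H2O2, THF/MeOH, rt
Reagents that add atoms: hydrogen peroxide, OO
Why: Tamao oxidation of the alkoxysilane converts the C–Si bond into C–OH and leaves the vinyl iodide and alkene untouched.

**Step 7**
Reactants: 10 the 3-(hydroxymethyl) compound
Product: 11 the corresponding cyclopentanecarbaldehyde (C6 aldehyde; ring stereocentres as in 7)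
Conditions: DMP, NaHCO3, CH2Cl2, 0 °C; used crude
Reagents that add atoms: none
Why: Buffered Dess–Martin oxidation gives the β,γ-unsaturated aldehyde under non-basic conditions that should avoid conjugation or epimerisation at C5.

**Step 8**
Reactants: 12 4-[(4-methoxyphenyl)methoxy]butanoic acid; 13 (R)-4-benzyl-1,3-thiazolidine-2-thione
Product: 14 (R)-4-benzyl-3-{4-[(4-methoxyphenyl)methoxy]butanoyl}-1,3-thiazolidine-2-thione
Conditions: EDC·HCl, DMAP, CH2Cl2, rt
Reagents that add atoms: none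
Why: Carbodiimide N-acylation of the auxiliary is routine.

**Step 9**
Reactants: 11 the cyclopentanecarbaldehyde; 14 (R)-4-benzyl-3-{4-[(4-methoxyphenyl)methoxy]butanoyl}-1,3-thiazolidine-2-thione
Product: 15 syn-aldol adduct (C6 carbinol, C7 bearing the 2-(PMB-oxy)ethyl chain and the acyl thiazolidinethione; 2R,3S in the propanoyl numbering)
Conditions: TiCl4, i-Pr2NEt, NMP, CH2Cl2, 0 °C then −78 °C
Reagents that add atoms: none
Why: Crimmins titanium-enolate aldol in the "Evans syn" mode (Zimmerman–Traxler transition state, enolate face fixed by the (R)-auxiliary) should set C6 and C7 under reagent control.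

**Step 10**
Reactants: 15 syn-aldol adduct
Product: 16 β-hydroxy aldehyde (C11 aldehyde)
Conditions: DIBAL-H, CH2Cl2, −78 °C
Reagents that add atoms: none
Why: Direct reductive cleavage of the N-acyl thiazolidinethione gives the aldehyde and frees the auxiliary.

**Step 11**
Reactants: 16 β-hydroxy aldehyde
Product: 18 cis-5,6-disubstituted 5,6-dihydro-2H-pyran-2-one (C6 bearing the cyclopentyl unit, C7 the 2-(PMB-oxy)ethyl chain), via Z-hydroxy enoate 17 (not isolated)
Conditions: (PhO)2P(O)CH2CO2Et, NaI, DBU, THF, 0 °C to rt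
Reagents that add atoms: ethyl 2-(diphenoxyphosphoryl)acetate, CCOC(=O)CP(=O)(Oc1ccccc1)Oc1ccccc1
Why: Ando Z-selective Horner–Wadsworth–Emmons olefination gives the (Z)-δ-hydroxy enoate, which lactonises to the unsaturated δ-lactone.

**Step 12**
Reactants: 18 the PMB-protected lactone
Product: 19 primary alcohol (C9–OH)
Conditions: DDQ, CH2Cl2/pH 7 buffer, 0 °C
Reagents that add atoms: none
Why: Oxidative PMB cleavage is selective in the presence of the silyl ether, vinyl iodide and enoate.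

**Step 13**
Reactants: 19 primary alcohol
Product: 20 aldehyde (C9)
Conditions: DMP, NaHCO3, CH2Cl2, rt
Reagents that add atoms: none
Why: Dess–Martin oxidation gives the aldehyde for ring closure.

**Step 14**
Reactants: 20 iodo-aldehyde
Product: 21 tricyclic lactone alcohol (trans-hydroazulene; free 9-OH, C10=C18H2, C4=C17H2, 3-OTBDPS, lactone cis-fused at C6–C7)
Conditions: CrCl2, NiCl2 (cat.), DMSO/THF, rt, 0.005 M
Reagents that add atoms: none
Why: Intramolecular Nozaki–Hiyama–Kishi addition of the vinylchromium to the aldehyde closes the seven-membered ring and should set C9 with the chromium alkoxide pseudo-equatorial, anti to the C1–C2 bond.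

**Step 15**
Reactants: 21 tricyclic lactone alcohol
Product: 22 3,9-bis(tert-butyldiphenylsilyl) tricyclic unsaturated lactone
Conditions: TBDPSCl, imidazole, DMAP, DMF, 40 °C
Reagents that add atoms: tert-butyl(chloro)diphenylsilane, CC(C)(C)[Si](Cl)(c1ccccc1)c1ccccc1
Why: Silylation protects O9 in the same way as O3.

**Step 16**
Reactants: 23 dimethyl (4R,5R)-2,2-dimethyl-1,3-dioxolane-4,5-dicarboxylate
Product: 24 methyl (4R,5S)-5-(hydroxymethyl)-2,2-dimethyl-1,3-dioxolane-4-carboxylate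
Conditions: NaBH4 (0.6 equiv), MeOH, 0 °C
Reagents that add atoms: none
Why: Mono-reduction of the C2-symmetric diester gives one product whichever ester reacts.

**Step 17**
Reactants: 24 methyl (4R,5S)-5-(hydroxymethyl)-2,2-dimethyl-1,3-dioxolane-4-carboxylate
Product: 26 methyl (4R,5S)-2,2-dimethyl-5-(2-methylprop-1-en-1-yl)-1,3-dioxolane-4-carboxylate, via formyl ester 25 (not isolated)
Conditions: DMP, NaHCO3, CH2Cl2; then i-PrPPh3I, n-BuLi, THF, −78 to 0 °C
Reagents that add atoms: isopropyltriphenylphosphonium iodide, CC(C)[P+](c1ccccc1)(c1ccccc1)c1ccccc1.[I-]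
Why: Oxidation and Wittig olefination with the non-stabilised ylide install the C14=C15 alkene, the trans-dioxolane being the stable arrangement.

**Step 18**
Reactants: 26 methyl (4R,5S)-2,2-dimethyl-5-(2-methylprop-1-en-1-yl)-1,3-dioxolane-4-carboxylate
Product: 27 (4R,5S)-2,2-dimethyl-5-(2-methylprop-1-en-1-yl)-1,3-dioxolane-4-carboxylic acid
Conditions: LiOH, THF/H2O, 0 °C; aq. NaHSO4
Reagents that add atoms: lithium hydroxide, [Li+].[OH-]
Why: Saponification gives the α-alkoxy acid that serves as radical precursor.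

**Step 19**
Reactants: 22 3,9-bis(tert-butyldiphenylsilyl) tricyclic unsaturated lactone; 27 (4R,5S)-2,2-dimethyl-5-(2-methylprop-1-en-1-yl)-1,3-dioxolane-4-carboxylic acid
Product: 28 saturated δ-lactone carrying the trans-dioxolane at C11 (C11–C12 bond formed)
Conditions: 27 (1.5 equiv), Ir[dF(CF3)ppy]2(dtbbpy)PF6 (2 mol%), K2HPO4, degassed DMF (0.3 M in 22), blue LEDs, rt
Reagents that add atoms: none
Why: Excited Ir(III) oxidises the carboxylate of 27, loss of CO2 gives the nucleophilic 1,3-dioxolan-4-yl radical at C12, this adds to C11 (the β-carbon of the unsaturated δ-lactone of 22), and the α-lactone radical at C19 is reduced by Ir(II) to the enolate and protonated. The closest known reaction type is the photoredox decarboxylative Giese addition of α-alkoxy acids to cyclic enoates; no ring is closed. C12 is controlled by the neighbouring C13 isobutenyl group, the radical reacting anti to it to give the trans-dioxolane whatever the C12 configuration of 27 was (stereoconvergent). C11 is controlled by the cis-fused lactone, which should be attacked on its convex face, anti to the C7–C8 bond. The step needs chemoselectivity for the enoate over the two 1,1-disubstituted alkenes, secured by the polarity match of the nucleophilic radical with electron-poor C11, and addition must outrun the 1,2-vinyl shift of the homoallylic radical, for which the acceptor is kept concentrated.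

**Step 20**
Reactants: 28 saturated δ-lactone adduct
Product: 31 C19-carboxylic acid with 6-O-tert-butyldimethylsilyl ether (seco acid of 28), via lithium hydroxy carboxylate 29 (not isolated), via bis-silyl derivative 30 (not isolated)
Conditions: LiOH, THF/H2O, rt, evaporate; TBSOTf, 2,6-lutidine, CH2Cl2, 0 °C; K2CO3, MeOH/THF/H2O
Reagents that add atoms: lithium hydroxide, [Li+].[OH-]; tert-butyldimethylsilyl trifluoromethanesulfonate, CC(C)(C)[Si](C)(C)OS(=O)(=O)C(F)(F)F
Why: Saponification opens the temporary lactone, silylation of the unacidified carboxylate salt caps O6 before relactonisation, and mild methanolysis cleaves only the silyl ester.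

**Step 21**
Reactants: 31 C19-carboxylic acid
Product: 33 C11-methyl compound (acetonide, 6-OTBS, 3,9-bis-OTBDPS), via Barton ester 32 (not isolated)
Conditions: N-hydroxypyridine-2-thione, EDC·HCl, DMAP, CH2Cl2, dark; then t-BuSH, hν (tungsten lamp), PhH, rt
Reagents that add atoms: none
Why: Barton reductive decarboxylation removes the tether carbon and leaves C19H3, the thiol trapping the primary radical faster than any cyclisation, which the trans-acetonide also disfavours.

**Step 22**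
Reactants: 33 C11-methyl compound
Product: 34 12,13-diol
Conditions: CSA (0.2 equiv), MeOH/CH2Cl2, 0 °C to rt
Reagents that add atoms: none
Why: Acid-catalysed transketalisation removes the acetonide while the TBDPS ethers and the hindered 6-OTBS ether should survive.

**Step 23**
Reactants: 34 12,13-diol
Product: 35 12,13-diacetate
Conditions: Ac2O, pyridine, DMAP, CH2Cl2, rt
Reagents that add atoms: acetic anhydride, CC(=O)OC(C)=O
Why: Only O12 and O13 are free, so acetylation is site-selective by protection.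

**Step 24**
Reactants: 35 12,13-diacetate
Product: 36 CNP0172457.2 (target)
Conditions: HF·pyridine, pyridine, THF, 0 °C to rt
Reagents that add atoms: none
Why: Buffered fluoride desilylation frees O3, O6 and O9 without touching the acetates.

**Compound list**

1 | (R)-4-[(tert-butyldimethylsilyl)oxy]cyclopent-2-en-1-one | O=C1C=C[C@H](O[Si](C)(C)C(C)(C)C)C1 | starting material
2 | trans-4-[(tert-butyldimethylsilyl)oxy]-3-[1-(trimethylsilyl)ethenyl]cyclopentan-1-one | O=C1C[C@@H](O[Si](C)(C)C(C)(C)C)[C@H](C(=C)[Si](C)(C)C)C1 | intermediate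
3 | (R)-4-[1-(trimethylsilyl)ethenyl]cyclopent-2-en-1-one | O=C1C=C[C@H](C(=C)[Si](C)(C)C)C1 | intermediate
4 | 2-[(dimethylamino)methyl]-3-{[dimethyl(propan-2-yloxy)silyl]methyl}-4-[1-(trimethylsilyl)ethenyl]cyclopentan-1-one (3,4-trans; C2 epimers) | CN(C)CC1[C@@H](C[Si](C)(C)OC(C)C)[C@H](C(=C)[Si](C)(C)C)CC1=O | intermediate
5 | N-methyl quaternary ammonium iodide of 4 | C[N+](C)(C)CC1[C@@H](C[Si](C)(C)OC(C)C)[C@H](C(=C)[Si](C)(C)C)CC1=O.[I-] | intermediate
6 | (3S,4R)-3-{[dimethyl(propan-2-yloxy)silyl]methyl}-2-methylidene-4-[1-(trimethylsilyl)ethenyl]cyclopentan-1-one | C=C1[C@@H](C[Si](C)(C)OC(C)C)[C@H](C(=C)[Si](C)(C)C)CC1=O | intermediate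
7 | (1S,3S,4R)-3-{[dimethyl(propan-2-yloxy)silyl]methyl}-2-methylidene-4-[1-(trimethylsilyl)ethenyl]cyclopentan-1-ol | C=C1[C@@H](C[Si](C)(C)OC(C)C)[C@H](C(=C)[Si](C)(C)C)C[C@@H]1O | intermediate
8 | tert-butyldiphenylsilyl ether of 7 | C=C1[C@@H](C[Si](C)(C)OC(C)C)[C@H](C(=C)[Si](C)(C)C)C[C@@H]1O[Si](c1ccccc1)(c1ccccc1)C(C)(C)C | intermediate
9 | 4-(1-iodoethenyl) analogue of 8 | C=C1[C@@H](C[Si](C)(C)OC(C)C)[C@H](C(I)=C)C[C@@H]1O[Si](c1ccccc1)(c1ccccc1)C(C)(C)C | intermediate
10 | 3-(hydroxymethyl) compound from 9 | C=C1[C@@H](CO)[C@H](C(I)=C)C[C@@H]1O[Si](c1ccccc1)(c1ccccc1)C(C)(C)C | intermediate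
11 | cyclopentanecarbaldehyde from 10 (trans-2-(1-iodoethenyl), 5-methylidene, 4-OTBDPS) | C=C1[C@@H](C=O)[C@H](C(I)=C)C[C@@H]1O[Si](c1ccccc1)(c1ccccc1)C(C)(C)C | intermediate
12 | 4-[(4-methoxyphenyl)methoxy]butanoic acid | COc1ccc(COCCCC(=O)O)cc1 | starting material
13 | (R)-4-benzyl-1,3-thiazolidine-2-thione | S=C1N[C@H](Cc2ccccc2)CS1 | starting material
14 | (R)-4-benzyl-3-{4-[(4-methoxyphenyl)methoxy]butanoyl}-1,3-thiazolidine-2-thione | COc1ccc(COCCCC(=O)N2[C@H](Cc3ccccc3)CSC2=S)cc1 | intermediate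
15 | syn-aldol adduct of 11 and 14 | C=C1[C@@H]([C@H](O)[C@H](C(=O)N2[C@H](Cc3ccccc3)CSC2=S)CCOCc2ccc(OC)cc2)[C@H](C(I)=C)C[C@@H]1O[Si](c1ccccc1)(c1ccccc1)C(C)(C)C | intermediate
16 | β-hydroxy aldehyde from 15 | C=C1[C@@H]([C@H](O)[C@H](C=O)CCOCc2ccc(OC)cc2)[C@H](C(I)=C)C[C@@H]1O[Si](c1ccccc1)(c1ccccc1)C(C)(C)C | intermediate
17 | ethyl (Z)-δ-hydroxy enoate from 16 | C=C1[C@@H]([C@H](O)[C@H](/C=C\C(=O)OCC)CCOCc2ccc(OC)cc2)[C@H](C(I)=C)C[C@@H]1O[Si](c1ccccc1)(c1ccccc1)C(C)(C)C | intermediate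
18 | cis-5-[2-(4-methoxybenzyloxy)ethyl]-6-(cyclopentyl unit)-5,6-dihydro-2H-pyran-2-one | C=C1[C@@H]([C@@H]2OC(=O)C=C[C@@H]2CCOCc2ccc(OC)cc2)[C@H](C(I)=C)C[C@@H]1O[Si](c1ccccc1)(c1ccccc1)C(C)(C)C | intermediate
19 | primary alcohol from 18 | C=C1[C@@H]([C@@H]2OC(=O)C=C[C@@H]2CCO)[C@H](C(I)=C)C[C@@H]1O[Si](c1ccccc1)(c1ccccc1)C(C)(C)C | intermediate
20 | aldehyde from 19 | C=C1[C@@H]([C@@H]2OC(=O)C=C[C@@H]2CC=O)[C@H](C(I)=C)C[C@@H]1O[Si](c1ccccc1)(c1ccccc1)C(C)(C)C | intermediate
21 | tricyclic unsaturated lactone with free 9-OH and 3-OTBDPS | C=C1[C@H]2[C@@H]3OC(=O)C=C[C@@H]3C[C@@H](O)C(=C)[C@@H]2C[C@@H]1O[Si](c1ccccc1)(c1ccccc1)C(C)(C)C | intermediate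
22 | 3,9-bis(tert-butyldiphenylsilyl) tricyclic unsaturated lactone | C=C1[C@H]2[C@@H]3OC(=O)C=C[C@@H]3C[C@@H](O[Si](c3ccccc3)(c3ccccc3)C(C)(C)C)C(=C)[C@@H]2C[C@@H]1O[Si](c1ccccc1)(c1ccccc1)C(C)(C)C | intermediate
23 | dimethyl (4R,5R)-2,2-dimethyl-1,3-dioxolane-4,5-dicarboxylate | COC(=O)[C@@H]1OC(C)(C)O[C@H]1C(=O)OC | starting material
24 | methyl (4R,5S)-5-(hydroxymethyl)-2,2-dimethyl-1,3-dioxolane-4-carboxylate | COC(=O)[C@@H]1OC(C)(C)O[C@H]1CO | intermediate
25 | methyl (4R,5R)-5-formyl-2,2-dimethyl-1,3-dioxolane-4-carboxylate | COC(=O)[C@@H]1OC(C)(C)O[C@H]1C=O | intermediate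
26 | methyl (4R,5S)-2,2-dimethyl-5-(2-methylprop-1-en-1-yl)-1,3-dioxolane-4-carboxylate | COC(=O)[C@@H]1OC(C)(C)O[C@H]1C=C(C)C | intermediate
27 | (4R,5S)-2,2-dimethyl-5-(2-methylprop-1-en-1-yl)-1,3-dioxolane-4-carboxylic acid | OC(=O)[C@@H]1OC(C)(C)O[C@H]1C=C(C)C | intermediate
28 | saturated δ-lactone adduct with trans-dioxolane at C11 | C=C1[C@H]2[C@@H]3OC(=O)C[C@@H]([C@@H]4OC(C)(C)O[C@H]4C=C(C)C)[C@@H]3C[C@@H](O[Si](c3ccccc3)(c3ccccc3)C(C)(C)C)C(=C)[C@@H]2C[C@@H]1O[Si](c1ccccc1)(c1ccccc1)C(C)(C)C | intermediate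
29 | lithium 6-hydroxy carboxylate (opened lactone) | C=C1[C@H]2[C@H](O)[C@H]([C@@H](CC(=O)[O-])[C@@H]3OC(C)(C)O[C@H]3C=C(C)C)C[C@@H](O[Si](c3ccccc3)(c3ccccc3)C(C)(C)C)C(=C)[C@@H]2C[C@@H]1O[Si](c1ccccc1)(c1ccccc1)C(C)(C)C.[Li+] | intermediate
30 | 6-O-TBS ether TBS ester | C=C1[C@H]2[C@H](O[Si](C)(C)C(C)(C)C)[C@H]([C@@H](CC(=O)O[Si](C)(C)C(C)(C)C)[C@@H]3OC(C)(C)O[C@H]3C=C(C)C)C[C@@H](O[Si](c3ccccc3)(c3ccccc3)C(C)(C)C)C(=C)[C@@H]2C[C@@H]1O[Si](c1ccccc1)(c1ccccc1)C(C)(C)C | intermediate
31 | 6-O-TBS C19-carboxylic acid | C=C1[C@H]2[C@H](O[Si](C)(C)C(C)(C)C)[C@H]([C@@H](CC(=O)O)[C@@H]3OC(C)(C)O[C@H]3C=C(C)C)C[C@@H](O[Si](c3ccccc3)(c3ccccc3)C(C)(C)C)C(=C)[C@@H]2C[C@@H]1O[Si](c1ccccc1)(c1ccccc1)C(C)(C)C | intermediate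
32 | O-acyl N-hydroxypyridine-2-thione (Barton) ester of 31 | C=C1[C@H]2[C@H](O[Si](C)(C)C(C)(C)C)[C@H]([C@@H](CC(=O)ON4C=CC=CC4=S)[C@@H]3OC(C)(C)O[C@H]3C=C(C)C)C[C@@H](O[Si](c3ccccc3)(c3ccccc3)C(C)(C)C)C(=C)[C@@H]2C[C@@H]1O[Si](c1ccccc1)(c1ccccc1)C(C)(C)C | intermediate
33 | C11-methyl compound (12,13-acetonide, 6-OTBS, 3,9-bis-OTBDPS) | C=C1[C@H]2[C@H](O[Si](C)(C)C(C)(C)C)[C@H]([C@@H](C)[C@@H]3OC(C)(C)O[C@H]3C=C(C)C)C[C@@H](O[Si](c3ccccc3)(c3ccccc3)C(C)(C)C)C(=C)[C@@H]2C[C@@H]1O[Si](c1ccccc1)(c1ccccc1)C(C)(C)C | intermediate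
34 | 12,13-diol | C=C1[C@H]2[C@H](O[Si](C)(C)C(C)(C)C)[C@H]([C@@H](C)[C@H](O)[C@H](C=C(C)C)O)C[C@@H](O[Si](c3ccccc3)(c3ccccc3)C(C)(C)C)C(=C)[C@@H]2C[C@@H]1O[Si](c1ccccc1)(c1ccccc1)C(C)(C)C | intermediate
35 | 12,13-diacetate | C=C1[C@H]2[C@H](O[Si](C)(C)C(C)(C)C)[C@H]([C@@H](C)[C@H](OC(C)=O)[C@H](C=C(C)C)OC(C)=O)C[C@@H](O[Si](c3ccccc3)(c3ccccc3)C(C)(C)C)C(=C)[C@@H]2C[C@@H]1O[Si](c1ccccc1)(c1ccccc1)C(C)(C)C | intermediate
36 | CNP0172457.2 | C=C1[C@H]2[C@H](O)[C@H]([C@@H](C)[C@H](OC(C)=O)[C@H](C=C(C)C)OC(C)=O)C[C@@H](O)C(=C)[C@@H]2C[C@@H]1O | target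

**Step count and risks**

Total step count: 24. Longest linear sequence: 20 steps (1–7, 9–15, 19–24).

The three steps most likely to fail:

- **Step 19.** The homoallylic dioxolanyl radical may undergo a 1,2-vinyl shift (through the cyclopropylcarbinyl radical) faster than it adds to the hindered enoate, which would erode the C13 configuration and the efficiency of the union. Fallback: setting out from 24, saponification should give the alkene-free donor (4R,5S)-5-(hydroxymethyl)-2,2-dimethyl-1,3-dioxolane-4-carboxylic acid F1, which cannot rearrange. The same decarboxylative addition to 22 should give the hydroxymethyl adduct F2. Dess–Martin oxidation to the dioxolane aldehyde F3 and Wittig olefination with isopropylidenetriphenylphosphorane would then build C14=C15 after the union and return to 28.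
- **Step 14.** The ring-closing addition may show poor facial selectivity at C9 on the flexible seven-membered transition state. Fallback: setting out from 20, the cyclisation is run without regard to C9, giving 21 together with its C9 epimer F4. The mixture is oxidised (Dess–Martin) to the exo-methylene ketone F5, and a reagent-controlled (S)-Me-CBS/catecholborane 1,2-reduction returns to 21.
- **Step 9.** The β,γ-unsaturated aldehyde 11 may isomerise into conjugation or epimerise at C5 under the Lewis-acidic titanium-enolate conditions. Fallback: setting out from 11, a neutral chiral-phosphoric-acid-catalysed allylboration with (Z)-2-[5-(4-methoxybenzyloxy)pent-2-en-1-yl]-4,4,5,5-tetramethyl-1,3,2-dioxaborolane (TRIP antipode chosen for the C6 configuration of 15) should give the syn homoallylic alcohol F6 with the C7 vinyl group. Acylation with acryloyl chloride gives the acrylate F7, and ring-closing metathesis (Grubbs II) between the acrylate and the C7 vinyl group returns to 18.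

**Further compounds**

F1 | step 19 | (4R,5S)-5-(hydroxymethyl)-2,2-dimethyl-1,3-dioxolane-4-carboxylic acid | OC(=O)[C@@H]1OC(C)(C)O[C@H]1CO
F2 | step 19 | hydroxymethyl-dioxolane analogue of 28 | C=C1[C@H]2[C@@H]3OC(=O)C[C@@H]([C@@H]4OC(C)(C)O[C@H]4CO)[C@@H]3C[C@@H](O[Si](c3ccccc3)(c3ccccc3)C(C)(C)C)C(=C)[C@@H]2C[C@@H]1O[Si](c1ccccc1)(c1ccccc1)C(C)(C)C
F3 | step 19 | formyl-dioxolane analogue of 28 | C=C1[C@H]2[C@@H]3OC(=O)C[C@@H]([C@@H]4OC(C)(C)O[C@H]4C=O)[C@@H]3C[C@@H](O[Si](c3ccccc3)(c3ccccc3)C(C)(C)C)C(=C)[C@@H]2C[C@@H]1O[Si](c1ccccc1)(c1ccccc1)C(C)(C)C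
F4 | step 14 | C9 epimer of 21 | C=C1[C@H]2[C@@H]3OC(=O)C=C[C@@H]3C[C@H](O)C(=C)[C@@H]2C[C@@H]1O[Si](c1ccccc1)(c1ccccc1)C(C)(C)C
F5 | step 14 | 9-oxo (exo-methylene ketone) analogue of 21 | C=C1[C@H]2[C@@H]3OC(=O)C=C[C@@H]3CC(=O)C(=C)[C@@H]2C[C@@H]1O[Si](c1ccccc1)(c1ccccc1)C(C)(C)C
F6 | step 9 | syn homoallylic alcohol (C6–OH, C7 vinyl) | C=C1[C@@H]([C@H](O)[C@H](C=C)CCOCc2ccc(OC)cc2)[C@H](C(I)=C)C[C@@H]1O[Si](c1ccccc1)(c1ccccc1)C(C)(C)C
F7 | step 9 | acrylate ester of F6 | C=C1[C@@H]([C@H](OC(=O)C=C)[C@H](C=C)CCOCc2ccc(OC)cc2)[C@H](C(I)=C)C[C@@H]1O[Si](c1ccccc1)(c1ccccc1)C(C)(C)C
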